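**Plan**

1. Retrosynthesis (chromene numbering; ring A = the dimethoxyphenol ring, ring B = the benzo ring of the chromene): first the ring-A O–CH3 bond ortho to the ketone is cut, then the O1–C2 bond of the pyran, then the C5–C(=O) and C4a–C4 bonds of ring B together.
2. Enabling feature: on ring B, C8a (bearing O1), C4a (bearing the alkene carbon C4) and C5 (bearing the ketone carbon) are three contiguous carbons. This is the ortho-substituent / ipso / ortho′ pattern of an aryl iodide in Pd/norbornene catalysis.
3. Forward: resorcinol is iodinated at C4 and bis-MOM protected, and 2,4,6-trimethoxybenzoic acid is converted to its chloride. A three-component Pd/norbornene coupling with 2-methylbut-3-en-2-ol then joins ring A, ring B and the C4 chain without closing a ring.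
4. Acidic methanol then frees the phenols and closes the pyran, the only ring made in the route. BCl3 finally uncovers the chelated ring-A phenol.
5. Stereochemistry: none to set. The E-alkene from the Heck termination is transient and is erased when the pyran closes.

Key step: step 4

Remark: the target has no stereocentre and its only C=C lies in a ring, so it is achiral and "single enantiomer" calls for no control element.

**Route**

Step 1
Reactants: 1 resorcinol
Product: 2 4-iodoresorcinol (4-iodobenzene-1,3-diol)
Conditions: ICl (1.0 equiv), Et2O, 0 °C → rt; aq. Na2SO3 wash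
Reagents that add atoms: iodine monochloride, ClI
Why: Electrophilic aromatic iodination with ICl in ether is the established entry to the 4-iodo isomer (para to one hydroxyl, ortho to the other), whereas the I2/NaHCO3/water variant, which favours C2, is avoided.

Step 2
Reactants: 2 4-iodoresorcinol
Product: 3 1-iodo-2,4-bis(methoxymethoxy)benzene
Conditions: MOMCl (2.6 equiv), iPr2NEt (3 equiv), CH2Cl2, 0 °C → rt
Reagents that add atoms: chloromethyl methyl ether, COCCl
Why: Amine-mediated O-alkylation of both phenols (MOM acetal protection) leaves the aryl iodide untouched and gives ethers that should tolerate hot carbonate and palladium in step 4.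

Step 3
Reactants: 4 2,4,6-trimethoxybenzoic acid
Product: 5 2,4,6-trimethoxybenzoyl chloride
Conditions: (COCl)2 (1.3 equiv), DMF (cat.), CH2Cl2, 0 °C → rt; evaporate, use crude
Reagents that add atoms: oxalyl chloride, O=C(Cl)C(Cl)=O
Why: Vilsmeier-type (chloroiminium) activation converts the acid into the acyl chloride without heating, which should avoid decarboxylation of this electron-rich acid.

Step 4
Reactants: 3 1-iodo-2,4-bis(methoxymethoxy)benzene; 5 2,4,6-trimethoxybenzoyl chloride; 6 2-methylbut-3-en-2-ol
Product: 7 (E)-[2-(3-hydroxy-3-methylbut-1-en-1-yl)-3,5-bis(methoxymethoxy)phenyl](2,4,6-trimethoxyphenyl)methanone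
Conditions: Pd(OAc)2 (10 mol %), P(2-furyl)3 (25 mol %), norbornene (2 equiv), Cs2CO3 (3 equiv), 5 (1.8 equiv, slow addition), 6 (2.5 equiv), toluene, 100 °C
Reagents that add atoms: none
Why: Oxidative addition of Pd(0) into the C–I bond of 3, exo insertion of norbornene and carbonate-assisted palladation of the only free ortho C–H (C6 of 3, the future C5) give the aryl–norbornyl palladacycle, which is acylated at its aryl carbon by 5 (oxidative addition to Pd(IV), then C(aryl)–C(acyl) reductive elimination); β-carbon elimination then expels norbornene, the 2,6-disubstituted arylpalladium inserts alkene 6 at its terminal carbon, and syn β-hydride elimination, possible only toward the benzylic carbon because the carbinol carbon is quaternary, releases 7 and Pd(0). The closest known reaction type is the Catellani ortho-acylation of ortho-substituted aryl iodides with aroyl chlorides terminated by a Heck reaction; the 2,6-dimethoxy substitution of 5 lies at the hindered end of that scope, which is why 5 is used in excess and added slowly. No ring is closed and no stereocentre is created; the E double bond follows from the syn-elimination geometry and is erased in step 5. Site selectivity (acyl at the future C5, alkenyl at the future C4a) is fixed by the position of iodine and by the ortho MOM ether, which blocks the other flank and lets norbornene leave only after acylation. The step also needs chemoselectivity against premature ipso-Heck coupling and against O-acylation of 6; excess strained norbornene (which inserts faster than 6), the furylphosphine ligand and the mutual hindrance of a tertiary alcohol and a 2,6-disubstituted aroyl chloride should secure it.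

Step 5
Reactants: 7 (E)-[2-(3-hydroxy-3-methylbut-1-en-1-yl)-3,5-bis(methoxymethoxy)phenyl](2,4,6-trimethoxyphenyl)methanone
Product: 9 (7-hydroxy-2,2-dimethyl-2H-chromen-5-yl)(2,4,6-trimethoxyphenyl)methanone, via free resorcinol carbinol 8 (not isolated)
Conditions: HCl (37 % aq., 5 equiv), MeOH, 45 °C
Reagents that add atoms: none
Why: Acid-catalysed acetal methanolysis removes both MOM groups to give 8, whose tertiary allylic carbinol, ortho and para to the freed phenols, ionises to a delocalised benzyl/allyl cation (the O-protonated vinyl ortho-quinone methide) in which the E geometry is lost, so that the C8a oxygen closes the pyran at C2 (oxa-6π closure of the quinone methide, overall a cyclodehydration), as is usual for ortho-(3-hydroxy-3-methylbutenyl)phenols.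

Step 6
Reactants: 9 (7-hydroxy-2,2-dimethyl-2H-chromen-5-yl)(2,4,6-trimethoxyphenyl)methanone
Product: 10 (7-hydroxy-2,2-dimethyl-2H-chromen-5-yl)(2-hydroxy-4,6-dimethoxyphenyl)methanone
Conditions: BCl3 (1 M in CH2Cl2, 3 equiv), CH2Cl2, −78 → 0 °C; aq. NaHCO3
Reagents that add atoms: none
Why: In this chelation-controlled BCl3 ether cleavage boron binds the ketone oxygen and one flanking ring-A methoxy group, chloride removes that methyl, and the resulting six-membered boron chelate protects the second (equivalent) ortho-methoxy group, while the para-methoxy group and the cyclic ether are not activated at low temperature.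

**Compound list**

1 | resorcinol (benzene-1,3-diol) | Oc1cccc(O)c1 | starting material
2 | 4-iodoresorcinol (4-iodobenzene-1,3-diol) | Oc1ccc(I)c(O)c1 | intermediate
3 | 1-iodo-2,4-bis(methoxymethoxy)benzene | COCOc1ccc(I)c(OCOC)c1 | intermediate
4 | 2,4,6-trimethoxybenzoic acid | COc1cc(OC)c(C(O)=O)c(OC)c1 | starting material
5 | 2,4,6-trimethoxybenzoyl chloride | COc1cc(OC)c(C(Cl)=O)c(OC)c1 | intermediate
6 | 2-methylbut-3-en-2-ol | CC(C)(O)C=C | starting material
7 | (E)-[2-(3-hydroxy-3-methylbut-1-en-1-yl)-3,5-bis(methoxymethoxy)phenyl](2,4,6-trimethoxyphenyl)methanone | COCOc1cc(OCOC)c(/C=C/C(C)(C)O)c(C(=O)c2c(OC)cc(OC)cc2OC)c1 | intermediate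
8 | (E)-[3,5-dihydroxy-2-(3-hydroxy-3-methylbut-1-en-1-yl)phenyl](2,4,6-trimethoxyphenyl)methanone | COc1cc(OC)c(C(=O)c2cc(O)cc(O)c2/C=C/C(C)(C)O)c(OC)c1 | intermediate (not isolated)
9 | (7-hydroxy-2,2-dimethyl-2H-chromen-5-yl)(2,4,6-trimethoxyphenyl)methanone | COc1cc(OC)c(C(=O)c2cc(O)cc3c2C=CC(C)(C)O3)c(OC)c1 | intermediate
10 | (7-hydroxy-2,2-dimethyl-2H-chromen-5-yl)(2-hydroxy-4,6-dimethoxyphenyl)methanone | COc1cc(O)c(C(=O)c2cc(O)cc3c2C=CC(C)(C)O3)c(OC)c1 | target

**Step count and risks**

Total step count: 6. Longest linear sequence: 5 steps (steps 1, 2, 4, 5, 6, from resorcinol); step 3 is a one-step side branch.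

Steps most likely to fail, riskiest first:

Step 4. Acylation of the aryl–norbornyl palladacycle by the hindered, electron-rich aroyl chloride may be slower than the competing pathways. The relay would then leak into direct ipso-Heck coupling or norbornene-retaining products, or the chloride would be consumed by O-acylation of the tertiary alcohol. The fallback gives up the relay and makes the two bonds one at a time by carbonyl addition and a plain Heck reaction. It sets out from alkene 6 (iodide 3 and chloride 5 are replaced by purchased 3,5-dihydroxybenzaldehyde and 1,3,5-trimethoxybenzene) and comes back to the route at 7. 3,5-Dihydroxybenzaldehyde would be protected (MOMCl, iPr2NEt, CH2Cl2) as 3,5-bis(methoxymethoxy)benzaldehyde F1. NBS in MeCN should brominate F1 at the position flanked by the formyl group and one ether oxygen and para to the other, giving 2-bromo-3,5-bis(methoxymethoxy)benzaldehyde F2. Lithiation of 1,3,5-trimethoxybenzene (n-BuLi, THF, 0 °C) would give 2,4,6-trimethoxyphenyllithium F3, whose addition to F2 at −78 °C should give racemic [2-bromo-3,5-bis(methoxymethoxy)phenyl](2,4,6-trimethoxyphenyl)methanol F4. Dess–Martin oxidation would give [2-bromo-3,5-bis(methoxymethoxy)phenyl](2,4,6-trimethoxyphenyl)methanone F5. A Heck reaction of F5 with 6 (Pd(OAc)2, P(o-tol)3, Et3N, DMF, 110 °C) would then deliver 7.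

Step 5. E→Z equilibration and ring closure of the ionised carbinol may be incomplete. The cation could be diverted into methanol adducts or captured by the neighbouring ketone oxygen, and the acid-sensitive chromene could oligomerise. The fallback closes the pyran at the saturated level and reintroduces the C3=C4 bond afterwards. It sets out from 7 and returns at 9. Hydrogenation of 7 (H2, 1 atm, Pd/C, EtOAc) would give [2-(3-hydroxy-3-methylbutyl)-3,5-bis(methoxymethoxy)phenyl](2,4,6-trimethoxyphenyl)methanone F6. Acidic methanol would remove the MOM groups and cyclise the tertiary carbinol onto the ortho phenol, giving (7-hydroxy-2,2-dimethylchroman-5-yl)(2,4,6-trimethoxyphenyl)methanone F7. DDQ in refluxing dioxane should then dehydrogenate the chroman, assisted by the para 7-hydroxyl, to 9.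

Step 6. The Lewis acid may ionise the allylic aryl ether of the chromene (ring opening, or HCl addition across C3=C4), or demethylation may run past the first ortho group. The fallback moves the chelation-controlled demethylation to the benzoic acid, before any acid-labile ring exists. It sets out from acid 4 and returns at target 10. BCl3 in CH2Cl2 would convert 4 into 2-hydroxy-4,6-dimethoxybenzoic acid F8. Acetylation (Ac2O, pyridine) would give 2-acetoxy-4,6-dimethoxybenzoic acid F9, and oxalyl chloride with catalytic DMF would give 2-acetoxy-4,6-dimethoxybenzoyl chloride F10. The Pd/norbornene coupling of step 4 with 3 and 6 would then give 2-{2-[(E)-3-hydroxy-3-methylbut-1-en-1-yl]-3,5-bis(methoxymethoxy)benzoyl}-3,5-dimethoxyphenyl acetate F11. The acidic methanol of step 5 should remove both MOM groups, close the pyran and methanolyse the aryl acetate in one operation, giving 10 directly.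

Further compounds
F1 | step 4 | 3,5-bis(methoxymethoxy)benzaldehyde | COCOc1cc(C=O)cc(OCOC)c1
F2 | step 4 | 2-bromo-3,5-bis(methoxymethoxy)benzaldehyde | COCOc1cc(OCOC)c(Br)c(C=O)c1
F3 | step 4 | 2,4,6-trimethoxyphenyllithium | [Li]c1c(OC)cc(OC)cc1OC
F4 | step 4 | racemic [2-bromo-3,5-bis(methoxymethoxy)phenyl](2,4,6-trimethoxyphenyl)methanol | COCOc1cc(OCOC)c(Br)c(C(O)c2c(OC)cc(OC)cc2OC)c1
F5 | step 4 | [2-bromo-3,5-bis(methoxymethoxy)phenyl](2,4,6-trimethoxyphenyl)methanone | COCOc1cc(OCOC)c(Br)c(C(=O)c2c(OC)cc(OC)cc2OC)c1
F6 | step 5 | [2-(3-hydroxy-3-methylbutyl)-3,5-bis(methoxymethoxy)phenyl](2,4,6-trimethoxyphenyl)methanone | COCOc1cc(OCOC)c(CCC(C)(C)O)c(C(=O)c2c(OC)cc(OC)cc2OC)c1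
F7 | step 5 | (7-hydroxy-2,2-dimethylchroman-5-yl)(2,4,6-trimethoxyphenyl)methanone | COc1cc(OC)c(C(=O)c2cc(O)cc3c2CCC(C)(C)O3)c(OC)c1
F8 | step 6 | 2-hydroxy-4,6-dimethoxybenzoic acid | COc1cc(O)c(C(O)=O)c(OC)c1
F9 | step 6 | 2-acetoxy-4,6-dimethoxybenzoic acid | COc1cc(OC(C)=O)c(C(O)=O)c(OC)c1
F10 | step 6 | 2-acetoxy-4,6-dimethoxybenzoyl chloride | COc1cc(OC(C)=O)c(C(Cl)=O)c(OC)c1
F11 | step 6 | 2-{2-[(E)-3-hydroxy-3-methylbut-1-en-1-yl]-3,5-bis(methoxymethoxy)benzoyl}-3,5-dimethoxyphenyl acetate | COCOc1cc(OCOC)c(/C=C/C(C)(C)O)c(C(=O)c2c(OC)cc(OC)cc2OC(C)=O)c1
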